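**Retrosynthetic overview**
1. Target 12 ⇐ 11 by cleavage of the two aryl methyl ethers (last step).
2. Key disconnection C2–C1′: the C2-zincated chromone 10 (an α-metalated enol ether, i.e. a masked acyl anion at the normally electrophilic C2 of the enone) is joined to the electrophilic CH2Br carbon of 1-bromopentadecane 9 under Pd catalysis.
3. Chromone 8 ⇐ acetophenone 5 by the enaminone annulation with DMF-DMA, the only ring-forming step.
4. 5 ⇐ 3 by selective O-methylation; 3 ⇐ 2′,4′,6′-trihydroxyacetophenone 1 by double C-methylation.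
5. Ring order: the benzene ring is bought (1), the pyranone ring is closed in step 3, and the side chain is attached last to the intact bicycle.

Assumption: the target has no stereocentre and no stereogenic double bond, so the structure drawn is its only stereoisomer and no stereocontrol is needed.

**Route**

Step 1
Reactants: 1 2′,4′,6′-trihydroxyacetophenone; 2 iodomethane
Product: 3 1-(2,4,6-trihydroxy-3,5-dimethylphenyl)ethan-1-one
Conditions: NaOMe (2.2 equiv), MeI (2.2 equiv), MeOH, 0 °C → reflux; chromatography
Reagents that add atoms: iodomethane, CI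
Why: C-alkylation of a phloroglucinol phenoxide (SN2 methylation of an ambident, enolate-like anion in a protic solvent) puts a methyl group on each of the two equivalent free ring carbons, and limiting base and MeI to about two equivalents holds back dearomatising gem-dimethylation.

Step 2
Reactants: 3 1-(2,4,6-trihydroxy-3,5-dimethylphenyl)ethan-1-one; 4 dimethyl sulfate
Product: 5 1-(2-hydroxy-4,6-dimethoxy-3,5-dimethylphenyl)ethan-1-one
Conditions: Me2SO4 (2.1 equiv), K2CO3 (2.5 equiv), acetone, reflux
Reagents that add atoms: dimethyl sulfate, COS(=O)(=O)OC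
Why: Williamson ether synthesis with a hard electrophile in an aprotic solvent gives O-methylation of two phenols, while the last ortho OH, hydrogen-bonded to the acetyl group, is left free.

Step 3
Reactants: 5 1-(2-hydroxy-4,6-dimethoxy-3,5-dimethylphenyl)ethan-1-one; 6 N,N-dimethylformamide dimethyl acetal (DMF-DMA)
Product: 8 5,7-dimethoxy-6,8-dimethyl-4H-chromen-4-one, via enaminone 7 (not isolated)
Conditions: DMF-DMA (2 equiv), toluene, 100 °C; concentrate; then AcOH, 100 °C
Reagents that add atoms: N,N-dimethylformamide dimethyl acetal, COC(OC)N(C)C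
Why: Condensation of the acetyl CH3 with the amide acetal gives the enaminone, and acid then drives 6-endo oxa-Michael addition of the phenol and loss of dimethylamine (enaminone route to 2,3-unsubstituted chromones).

Step 4
Reactants: 8 5,7-dimethoxy-6,8-dimethyl-4H-chromen-4-one; 9 1-bromopentadecane
Product: 11 5,7-dimethoxy-6,8-dimethyl-2-pentadecyl-4H-chromen-4-one, via bis(chromon-2-yl)zinc 10 (not isolated)
Conditions: TMP2Zn·2MgCl2·2LiCl (0.6 equiv; TMP = 2,2,6,6-tetramethylpiperidide), THF, −30 → 0 °C; then 9 (1.5 equiv), Pd2(dba)3 (2 mol %), PCyp3 (tricyclopentylphosphine, 8 mol %), N-methylimidazole (1.2 equiv), THF/NMP 2:1, 80 °C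
Reagents that add atoms: 1-bromopentadecane, CCCCCCCCCCCCCCCBr
Why: Proposed new method: MgCl2 held between the C4 carbonyl and the 5-OMe gives the pyranone pyrylium-like character, which makes C2–H the most acidic site and blocks carbonyl-directed C3 metalation, so the zinc amide gives the C2-zinc species 10, an α-metalated enol ether that acts as a masked acyl anion at the normally electrophilic C2; the zerovalent palladium/PCyp3 catalyst then adds oxidatively to the primary bromide in an SN2-type step, takes the chromonyl group from zinc and reductively eliminates faster than β-hydride elimination; the closest known reaction types are the C2-zincation/Negishi arylation of chromones and the Negishi coupling of alkenylzinc reagents with unactivated primary alkyl halides (no stereocentre is formed; the aryl ring is fully substituted, so no competing ring C–H exists).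

Step 5
Reactants: 11 5,7-dimethoxy-6,8-dimethyl-2-pentadecyl-4H-chromen-4-one
Product: 12 5,7-dihydroxy-6,8-dimethyl-2-pentadecyl-4H-chromen-4-one
Conditions: BBr3 (5 equiv), CH2Cl2, −78 °C → rt; then H2O
Reagents that add atoms: none
Why: Lewis-acid ether cleavage (BBr3 demethylation): boron binds each ether oxygen (the 5-OMe helped by chelation to C4=O, the 7-OMe twisted out of plane by its two ortho methyls and therefore basic) and bromide removes the methyl group by SN2, while the chromone and the alkyl chain are inert.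

**Compound list**
1 | 1-(2,4,6-trihydroxyphenyl)ethan-1-one (2′,4′,6′-trihydroxyacetophenone) | CC(=O)c1c(O)cc(O)cc1O | starting material
2 | iodomethane | CI | starting material
3 | 1-(2,4,6-trihydroxy-3,5-dimethylphenyl)ethan-1-one | CC(=O)c1c(O)c(C)c(O)c(C)c1O | intermediate
4 | dimethyl sulfate | COS(=O)(=O)OC | starting material
5 | 1-(2-hydroxy-4,6-dimethoxy-3,5-dimethylphenyl)ethan-1-one | CC(=O)c1c(O)c(C)c(OC)c(C)c1OC | intermediate
6 | N,N-dimethylformamide dimethyl acetal | COC(OC)N(C)C | starting material
7 | (E)-3-(dimethylamino)-1-(2-hydroxy-4,6-dimethoxy-3,5-dimethylphenyl)prop-2-en-1-one | CN(C)/C=C/C(=O)c1c(O)c(C)c(OC)c(C)c1OC | intermediate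
8 | 5,7-dimethoxy-6,8-dimethyl-4H-chromen-4-one | COc1c(C)c(OC)c2c(c1C)occc2=O | intermediate
9 | 1-bromopentadecane | CCCCCCCCCCCCCCCBr | starting material
10 | bis(5,7-dimethoxy-6,8-dimethyl-4-oxo-4H-chromen-2-yl)zinc, as its MgCl2/LiCl complex | COc1c(C)c(OC)c2c(c1C)oc(cc2=O)[Zn]c1cc(=O)c2c(OC)c(C)c(OC)c(C)c2o1 | intermediate
11 | 5,7-dimethoxy-6,8-dimethyl-2-pentadecyl-4H-chromen-4-one | CCCCCCCCCCCCCCCc1cc(=O)c2c(OC)c(C)c(OC)c(C)c2o1 | intermediate
12 | 5,7-dihydroxy-6,8-dimethyl-2-pentadecyl-4H-chromen-4-one | CCCCCCCCCCCCCCCc1cc(=O)c2c(O)c(C)c(O)c(C)c2o1 | target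

**Totals**
Total step count: 5. Longest linear sequence: 5 steps (1 → 3 → 5 → 8 → 11 → 12).

**Steps most likely to fail, and fallbacks**

Step 4 (key coupling). The risks are partial C3 instead of C2 zincation, and slow oxidative addition of the unactivated bromide with β-hydride elimination, which would return 8 and pentadecene. A D2O quench of 10 should be run first to confirm the site of metalation. Fallback, setting out from 10 (made from 8 as in step 4) and coming back at 11: keep the C2-zinc nucleophile but give it an sp2 electrophile. Takai olefination of tetradecanal (CHI3, CrCl2, THF) gives (E)-1-iodopentadec-1-ene F1. Negishi coupling of 10 with F1 (Pd(PPh3)4, THF, 25–50 °C, the alkenyl counterpart of the aryl iodide couplings established for C2-zincated chromones) gives 5,7-dimethoxy-6,8-dimethyl-2-[(E)-pentadec-1-en-1-yl]-4H-chromen-4-one F2. Hydrogenation of the side-chain alkene only (H2, 1 atm, Pd/C, EtOAc; the pyranone C2=C3 bond is not reduced, as in the hydrogenation of 2-styrylchromones to 2-phenethylchromones) then gives 11. The E/Z ratio of F1 does not matter because the alkene is removed.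

Step 1 (double C-methylation). The risks are mono-, O- and gem-dimethylated by-products and a modest isolated yield. Fallback, setting out from 1 and coming back at 3: a double phenolic Mannich reaction (aqueous CH2O, Me2NH, EtOH, rt) gives 1-{3,5-bis[(dimethylamino)methyl]-2,4,6-trihydroxyphenyl}ethan-1-one F3. Hydrogenolysis of the two benzylic C–N bonds (H2, 4 bar, Pd/C, AcOH, 60 °C) then gives 3. Aminomethylation stops at one substituent per ring carbon, so gem-dialkylation is excluded.

Step 5 (double demethylation). The risk is incomplete cleavage of the 7-OMe flanked by two methyl groups, or loss of the lipophilic product on work-up. Fallback, setting out from 3 and coming back at 12: carry benzyl ethers in place of methyl ethers.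
- BnBr, K2CO3, acetone, reflux gives 1-[4,6-bis(benzyloxy)-2-hydroxy-3,5-dimethylphenyl]ethan-1-one F4.
- DMF-DMA, then AcOH, passes through the enaminone (E)-1-[4,6-bis(benzyloxy)-2-hydroxy-3,5-dimethylphenyl]-3-(dimethylamino)prop-2-en-1-one F5 to 5,7-bis(benzyloxy)-6,8-dimethyl-4H-chromen-4-one F6.
- Zincation as in step 4 gives bis[5,7-bis(benzyloxy)-6,8-dimethyl-4-oxo-4H-chromen-2-yl]zinc F7, and coupling with 9 gives 5,7-bis(benzyloxy)-6,8-dimethyl-2-pentadecyl-4H-chromen-4-one F8.
- Hydrogenolysis (H2, Pd/C, EtOAc/EtOH, rt) gives 12.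

**Further compounds**
F1 | step 4 | (E)-1-iodopentadec-1-ene | CCCCCCCCCCCCC/C=C/I
F2 | step 4 | 5,7-dimethoxy-6,8-dimethyl-2-[(E)-pentadec-1-en-1-yl]-4H-chromen-4-one | CCCCCCCCCCCCC/C=C/c1cc(=O)c2c(OC)c(C)c(OC)c(C)c2o1
F3 | step 1 | 1-{3,5-bis[(dimethylamino)methyl]-2,4,6-trihydroxyphenyl}ethan-1-one | CC(=O)c1c(O)c(CN(C)C)c(O)c(CN(C)C)c1O
F4 | step 5 | 1-[4,6-bis(benzyloxy)-2-hydroxy-3,5-dimethylphenyl]ethan-1-one | CC(=O)c1c(O)c(C)c(OCc2ccccc2)c(C)c1OCc1ccccc1
F5 | step 5 | (E)-1-[4,6-bis(benzyloxy)-2-hydroxy-3,5-dimethylphenyl]-3-(dimethylamino)prop-2-en-1-one | CN(C)/C=C/C(=O)c1c(O)c(C)c(OCc2ccccc2)c(C)c1OCc1ccccc1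
F6 | step 5 | 5,7-bis(benzyloxy)-6,8-dimethyl-4H-chromen-4-one | Cc1c(OCc2ccccc2)c(C)c2occc(=O)c2c1OCc1ccccc1
F7 | step 5 | bis[5,7-bis(benzyloxy)-6,8-dimethyl-4-oxo-4H-chromen-2-yl]zinc | O=c1cc([Zn]c2cc(=O)c3c(OCc4ccccc4)c(C)c(OCc4ccccc4)c(C)c3o2)oc2c(C)c(OCc3ccccc3)c(C)c(OCc3ccccc3)c12
F8 | step 5 | 5,7-bis(benzyloxy)-6,8-dimethyl-2-pentadecyl-4H-chromen-4-one | CCCCCCCCCCCCCCCc1cc(=O)c2c(OCc3ccccc3)c(C)c(OCc3ccccc3)c(C)c2o1
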